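## Retrosynthetic overview

- The target is epioritin-(4β→6)-oritin-4α-ol: upper unit (2R,3R,4S), lower unit (2R,3S,4R), joined C4→C6. The interflavanyl bond is cut last, into a 2,3-cis flavan-4-yl cation (stored as its 4β-benzylsulfanyl ether) and free oritin-4α-ol, as in proanthocyanidin chain extension.
- Both halves come from one (2R,3R)-dihydroflavonol. The lower half needs only C4 carbonyl reduction. The upper half is inverted at C3 through a 3α,4α-epoxide that thiolate opens at C4.
- Ring C is formed once, from the 2'-hydroxychalcone, by oxa-Michael closure (chalcone isomerase-like) and enolate hydroxylation (flavanone 3-hydroxylase-like) in one flask under a chiral phase-transfer catalyst.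
- The chalcone comes from 2,3,4-trihydroxyacetophenone and 4-(methoxymethoxy)benzaldehyde.
- Ring order: ring C (step 3, serving both halves), then a transient oxirane across C3–C4 of the upper half (step 7); the union forms no ring.

Assumption: 4-(methoxymethoxy)benzaldehyde is bought as a catalogue compound; flavan numbering (O1, C2, C3, C4; rings A, B, C) is used, with α meaning the face that carries the 2-aryl group.

## Route

Step 1
Reactants: 1 2,3,4-trihydroxyacetophenone
Product: 2 1-[2-hydroxy-3,4-bis(methoxymethoxy)phenyl]ethan-1-one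
Conditions: MOMCl (2.2 equiv), K2CO3 (2.5 equiv), acetone, 0 °C to rt, N2
Reagents that add atoms: chloromethyl methyl ether (MOMCl), COCCl
Why: Williamson-type O-alkylation (MOM protection) takes the phenols at C3 and C4, while the 2-OH, held in a hydrogen bond to the acetyl carbonyl, stays free for the later ring closure.

Step 2
Reactants: 2 1-[2-hydroxy-3,4-bis(methoxymethoxy)phenyl]ethan-1-one; 3 4-(methoxymethoxy)benzaldehyde
Product: 4 (E)-1-[2-hydroxy-3,4-bis(methoxymethoxy)phenyl]-3-[4-(methoxymethoxy)phenyl]prop-2-en-1-one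
Conditions: KOH (50% aq.), EtOH, rt, 36 h, N2; then cold dilute AcOH to pH 6
Reagents that add atoms: none
Why: Claisen–Schmidt condensation (aldol addition, then E1cB dehydration) gives the thermodynamically favoured E-enone, and MOM ethers are inert to hydroxide.

Step 3
Reactants: 4 (E)-1-[2-hydroxy-3,4-bis(methoxymethoxy)phenyl]-3-[4-(methoxymethoxy)phenyl]prop-2-en-1-one
Product: 6 (2R,3R)-3-hydroxy-7,8-bis(methoxymethoxy)-2-[4-(methoxymethoxy)phenyl]chroman-4-one, via (2S)-flavanone 5 (not isolated)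
Conditions: N-[4-(trifluoromethyl)benzyl]cinchonidinium or -cinchoninium bromide (10 mol%, the pseudo-enantiomer that furnishes (2R,3R)-6), 30% aq. H2O2 (3 equiv), LiOH·H2O (0.5 equiv), toluene/H2O, −10 °C, Ar, dark; stopped at about 80% conversion
Reagents that add atoms: hydrogen peroxide, OO
Why: Proposed new method: an asymmetric, interrupted Algar–Flynn–Oyamada cascade in which the chiral ammonium carries the 2'-phenoxide of 4 into toluene, reversible 6-endo oxa-Michael closure gives the ammonium enolate of flavanone 5, and H2O2 held by the catalyst's C9 hydroxyl hydroxylates that enolate anti to the 2-aryl group, so C3 is set trans to C2 by substrate control and C2 by Curtin–Hammett selection between the rapidly interconverting enolate antipodes (a competing epoxide pathway converges on the same trans product; the cinchonidinium and cinchoninium pseudo-enantiomers give either series, and the (2R,3R) sense is confirmed on crystalline 7); the closest known reaction types are the low-temperature Algar–Flynn–Oyamada oxidation that stops at the dihydroflavonol, cinchona phase-transfer α-hydroxylation of ketone enolates, and phase-transfer Weitz–Scheffer epoxidation of chalcones.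

Step 4
Reactants: 6 (2R,3R)-3-hydroxy-7,8-bis(methoxymethoxy)-2-[4-(methoxymethoxy)phenyl]chroman-4-one
Product: 7 (2R,3R)-3,7,8-trihydroxy-2-(4-hydroxyphenyl)chroman-4-one
Conditions: HCl (1.5 M in MeOH), 45 °C, 2 h, Ar; recrystallised from aq. MeOH
Reagents that add atoms: none
Why: Acid-catalysed acetal exchange (MOM transfer to methanol) frees the three phenols, the acid-stable 2,3-trans dihydroflavonol keeps both stereocentres, and crystallisation upgrades the enantiomeric purity.

Step 5
Reactants: 7 (2R,3R)-3,7,8-trihydroxy-2-(4-hydroxyphenyl)chroman-4-one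
Product: 8 (2R,3S,4R)-2-(4-hydroxyphenyl)chromane-3,4,7,8-tetrol (oritin-4α-ol, 2,3-trans-3,4-trans)
Conditions: NaBH4 (6 equiv), EtOH, 0 °C to rt, Ar; acetone quench, pH 6 phosphate buffer, EtOAc
Reagents that add atoms: none
Why: Hydride reduction of the C4 ketone goes by axial attack on the β-face of the half-chair, giving the equatorial 4α-alcohol trans to the 3β-hydroxyl, the known diastereoselectivity of NaBH4 with 2,3-trans dihydroflavonols.

Step 6
Reactants: 6 (2R,3R)-3-hydroxy-7,8-bis(methoxymethoxy)-2-[4-(methoxymethoxy)phenyl]chroman-4-one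
Product: 9 (2R,3R)-7,8-bis(methoxymethoxy)-2-[4-(methoxymethoxy)phenyl]-4-oxochroman-3-yl methanesulfonate
Conditions: MsCl (1.5 equiv), Et3N (2 equiv), CH2Cl2, −20 to 0 °C; used crude
Reagents that add atoms: methanesulfonyl chloride, CS(=O)(=O)Cl
Why: Sulfonylation of the only free hydroxyl (sulfene pathway) keeps the C3 configuration and arms that carbon for inversion, and no anti-periplanar hydrogen is available for elimination to the flavone.

Step 7
Reactants: 9 (2R,3R)-7,8-bis(methoxymethoxy)-2-[4-(methoxymethoxy)phenyl]-4-oxochroman-3-yl methanesulfonate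
Product: 12 (2R,3S,4S)-4-(benzylsulfanyl)-7,8-bis(methoxymethoxy)-2-[4-(methoxymethoxy)phenyl]chroman-3-ol, via mesyloxy alcohol 10 (not isolated), via epoxide 11 (not isolated)
Conditions: NaBH4 (1.5 equiv), THF/MeOH (9:1), −30 °C; then KOtBu (1.2 equiv), THF, 0 °C, 15 min; then BnSH (3 equiv) premixed with KOtBu (2 equiv), THF, 0 °C to rt, Ar
Reagents that add atoms: phenylmethanethiol (BnSH), SCc1ccccc1
Why: Axial hydride delivery gives the 4α-alkoxide trans to the 3β-mesylate, intramolecular Williamson closure (halohydrin-type epoxide formation) inverts C3 to give the 3α,4α-epoxide on the face of the 2-aryl group, and thiolate opens it at the benzylic, 7-oxygen-activated C4 from the β-face (trans-diaxial epoxide opening), which leaves the 2,3-cis-3,4-trans pattern.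

Step 8
Reactants: 12 (2R,3S,4S)-4-(benzylsulfanyl)-7,8-bis(methoxymethoxy)-2-[4-(methoxymethoxy)phenyl]chroman-3-ol
Product: 13 (2R,3S,4S)-4-(benzylsulfanyl)-2-(4-hydroxyphenyl)chromane-3,7,8-triol (4β-benzylsulfanylepioritin)
Conditions: HCl (1.5 M in MeOH), BnSH (2 equiv, additive), 40 °C, 2 h, Ar
Reagents that add atoms: none
Why: Acid-catalysed MOM cleavage (acetal exchange) frees the phenols, while the benzylic C–S bond is the stable end point of acid thiolysis, so C4 keeps its β-sulfanyl group trans to the 3-hydroxyl.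

Step 9
Reactants: 13 (2R,3S,4S)-4-(benzylsulfanyl)-2-(4-hydroxyphenyl)chromane-3,7,8-triol; 8 (2R,3S,4R)-2-(4-hydroxyphenyl)chromane-3,4,7,8-tetrol (4 equiv)
Product: 14 (2R,3S,4R)-2-(4-hydroxyphenyl)-6-[(2R,3R,4S)-3,7,8-trihydroxy-2-(4-hydroxyphenyl)chroman-4-yl]chromane-3,4,7,8-tetrol (epioritin-(4β→6)-oritin-4α-ol)
Conditions: AgBF4 (2.5 equiv), THF, 0 °C, dark, Ar, slow addition of 13 to 8 and AgBF4, 1 h; aq. NaHCO3 quench; Sephadex LH-20 (EtOH)
Reagents that add atoms: none
Why: Thiophilic activation of the C4 thioether by AgBF4 releases the 2,3-cis flavan-4-yl cation without ionising the 4-hydroxyl of 8, and Friedel–Crafts-type attack by C6 of 8 (ortho to the 7-OH, para to the ring oxygen, less hindered than C5) comes from the β-face, anti to the 3α-hydroxyl and the 2α-aryl group, which sets (4S).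

## Compound list

1 | 2,3,4-trihydroxyacetophenone | CC(=O)c1ccc(O)c(O)c1O | starting material
2 | 1-[2-hydroxy-3,4-bis(methoxymethoxy)phenyl]ethan-1-one | CC(=O)c1ccc(OCOC)c(OCOC)c1O | intermediate
3 | 4-(methoxymethoxy)benzaldehyde | COCOc1ccc(C=O)cc1 | starting material
4 | (E)-1-[2-hydroxy-3,4-bis(methoxymethoxy)phenyl]-3-[4-(methoxymethoxy)phenyl]prop-2-en-1-one | COCOc1ccc(/C=C/C(=O)c2ccc(OCOC)c(OCOC)c2O)cc1 | intermediate
5 | (2S)-7,8-bis(methoxymethoxy)-2-[4-(methoxymethoxy)phenyl]chroman-4-one, present as its ammonium enolate | COCOc1ccc([C@@H]2CC(=O)c3ccc(OCOC)c(OCOC)c3O2)cc1 | intermediate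
6 | (2R,3R)-3-hydroxy-7,8-bis(methoxymethoxy)-2-[4-(methoxymethoxy)phenyl]chroman-4-one (2,3-trans) | COCOc1ccc([C@H]2Oc3c(ccc(OCOC)c3OCOC)C(=O)[C@@H]2O)cc1 | intermediate
7 | (2R,3R)-3,7,8-trihydroxy-2-(4-hydroxyphenyl)chroman-4-one | Oc1ccc([C@H]2Oc3c(ccc(O)c3O)C(=O)[C@@H]2O)cc1 | intermediate
8 | (2R,3S,4R)-2-(4-hydroxyphenyl)chromane-3,4,7,8-tetrol (oritin-4α-ol) | Oc1ccc([C@H]2Oc3c(ccc(O)c3O)[C@@H](O)[C@@H]2O)cc1 | intermediate
9 | (2R,3R)-7,8-bis(methoxymethoxy)-2-[4-(methoxymethoxy)phenyl]-4-oxochroman-3-yl methanesulfonate | COCOc1ccc([C@H]2Oc3c(ccc(OCOC)c3OCOC)C(=O)[C@@H]2OS(C)(=O)=O)cc1 | intermediate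
10 | (2R,3S,4R)-4-hydroxy-7,8-bis(methoxymethoxy)-2-[4-(methoxymethoxy)phenyl]chroman-3-yl methanesulfonate (3β-OMs, 4α-OH) | COCOc1ccc([C@H]2Oc3c(ccc(OCOC)c3OCOC)[C@@H](O)[C@@H]2OS(C)(=O)=O)cc1 | intermediate
11 | (2R,3R,4R)-3,4-epoxy-7,8-bis(methoxymethoxy)-2-[4-(methoxymethoxy)phenyl]chromane (flavan numbering; epoxide oxygen α, cis to the 2-aryl group) | COCOc1ccc([C@H]2Oc3c(ccc(OCOC)c3OCOC)[C@H]4O[C@@H]24)cc1 | intermediate
12 | (2R,3S,4S)-4-(benzylsulfanyl)-7,8-bis(methoxymethoxy)-2-[4-(methoxymethoxy)phenyl]chroman-3-ol | COCOc1ccc([C@H]2Oc3c(ccc(OCOC)c3OCOC)[C@H](SCc3ccccc3)[C@H]2O)cc1 | intermediate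
13 | (2R,3S,4S)-4-(benzylsulfanyl)-2-(4-hydroxyphenyl)chromane-3,7,8-triol | Oc1ccc([C@H]2Oc3c(ccc(O)c3O)[C@H](SCc3ccccc3)[C@H]2O)cc1 | intermediate
14 | (2R,3S,4R)-2-(4-hydroxyphenyl)-6-[(2R,3R,4S)-3,7,8-trihydroxy-2-(4-hydroxyphenyl)chroman-4-yl]chromane-3,4,7,8-tetrol | Oc1ccc([C@H]2Oc3c(ccc(O)c3O)[C@H](c3cc4c(c(O)c3O)O[C@H](c3ccc(O)cc3)[C@@H](O)[C@@H]4O)[C@H]2O)cc1 | target

## Step count and risks

Total steps: 9. Longest linear sequence: 7 (steps 1, 2, 3, 6, 7, 8, 9).

**Step 3 (one-flask asymmetric ring closure and hydroxylation).** The risks are low enantioselectivity, over-oxidation to the achiral flavonol, and aurone formation. Residual minor enantiomer is removed by crystallisation of 7 (and of 9), and otherwise as diastereomeric dimers at 14. The fallback sets out from 4 and returns at 6. The chelated 2'-hydroxyl of 4 is alkylated (allyl bromide, K2CO3, DMF, 60 °C) to the 2'-O-allyl chalcone F1. Juliá–Colonna epoxidation (poly-L-leucine, urea–H2O2, DBU, THF) then gives the (αR,βS)-epoxide F2 by reagent control. Deallylation with zerovalent palladium (Pd(PPh3)4, morpholine, THF) frees the phenol, which opens the epoxide 6-endo at the benzylic carbon with inversion to give 6.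

**Step 7 (reduction, epoxide closure, thiolate opening).** The risks are the wrong C4 alcohol (which cannot close), direct thiolate displacement at C3, and attack at the wrong epoxide carbon. The fallback sets out from 6 and returns at 13. Mitsunobu inversion of 6 with 4-nitrobenzoic acid (PPh3, DIAD, THF, 0 °C) gives the 2,3-cis 3-O-(4-nitrobenzoyl) dihydroflavonol F3. NaBH4 at −20 °C followed by K2CO3 in MeOH gives the tri-MOM epioritin-4α-ol F4 (2,3-cis-3,4-cis diol). Thiolysis with BnSH in methanolic HCl (the conditions of step 8) replaces the 4-hydroxyl from the β-face and removes the MOM groups, giving 13.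

**Step 9 (union on free phenols).** The risks are self-condensation of 13, attack at C5 or on oxygen, and acid released during the reaction acting on the 4-hydroxyl. The fallback sets out from 13 and 8 and returns at 14. The three phenols of each partner are masked (allyl bromide, K2CO3, acetone, Ar) to give the tri-O-allyl thioether F5 and the tri-O-allyl oritin-4α-ol F6. These are joined with AgBF4 in CH2Cl2 at −20 °C to the hexa-O-allyl dimer F7, where only carbon nucleophiles of the aromatic ring compete. Pd(PPh3)4 and morpholine in THF/MeOH at rt then remove the six allyl groups under neutral conditions that spare the benzylic 4-hydroxyl, giving 14.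

## Further compounds

F1 | step 3 | (E)-1-[3,4-bis(methoxymethoxy)-2-(prop-2-enyloxy)phenyl]-3-[4-(methoxymethoxy)phenyl]prop-2-en-1-one | COCOc1ccc(/C=C/C(=O)c2ccc(OCOC)c(OCOC)c2OCC=C)cc1
F2 | step 3 | [(2R,3S)-3-[4-(methoxymethoxy)phenyl]oxiran-2-yl]-[3,4-bis(methoxymethoxy)-2-(prop-2-enyloxy)phenyl]methanone | COCOc1ccc([C@@H]2O[C@H]2C(=O)c2ccc(OCOC)c(OCOC)c2OCC=C)cc1
F3 | step 7 | (2R,3S)-7,8-bis(methoxymethoxy)-2-[4-(methoxymethoxy)phenyl]-4-oxochroman-3-yl 4-nitrobenzoate | COCOc1ccc([C@H]2Oc3c(ccc(OCOC)c3OCOC)C(=O)[C@H]2OC(=O)c2ccc(cc2)[N+](=O)[O-])cc1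
F4 | step 7 | (2R,3R,4R)-7,8-bis(methoxymethoxy)-2-[4-(methoxymethoxy)phenyl]chromane-3,4-diol | COCOc1ccc([C@H]2Oc3c(ccc(OCOC)c3OCOC)[C@@H](O)[C@H]2O)cc1
F5 | step 9 | (2R,3S,4S)-4-(benzylsulfanyl)-7,8-bis(prop-2-enyloxy)-2-[4-(prop-2-enyloxy)phenyl]chroman-3-ol | C=CCOc1ccc([C@H]2Oc3c(ccc(OCC=C)c3OCC=C)[C@H](SCc3ccccc3)[C@H]2O)cc1
F6 | step 9 | (2R,3S,4R)-7,8-bis(prop-2-enyloxy)-2-[4-(prop-2-enyloxy)phenyl]chromane-3,4-diol | C=CCOc1ccc([C@H]2Oc3c(ccc(OCC=C)c3OCC=C)[C@@H](O)[C@@H]2O)cc1
F7 | step 9 | (2R,3S,4R)-6-[(2R,3R,4R)-3-hydroxy-7,8-bis(prop-2-enyloxy)-2-[4-(prop-2-enyloxy)phenyl]chroman-4-yl]-7,8-bis(prop-2-enyloxy)-2-[4-(prop-2-enyloxy)phenyl]chromane-3,4-diol | C=CCOc1ccc([C@H]2Oc3c(ccc(OCC=C)c3OCC=C)[C@H](c3cc4c(c(OCC=C)c3OCC=C)O[C@H](c3ccc(OCC=C)cc3)[C@@H](O)[C@@H]4O)[C@H]2O)cc1
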